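**Strategy.** Atom numbering: ring C is C1–C2–C3–C9–C13, the cyclobutane C3–C4–C8–C9, ring A C4–C5–C6–C7–C8, the lactone C9–O10–C11–C12=C13. The plan hinges on cutting C2–C3. In the target this bond and the C9–C13 bond leave the cyclobutane on the same face, so a C2 rhodium carbenoid hung from C9 via C13 and C1 faces the methine hydrogen of a C3-methyl precursor and replaces it with retention. One operation thus closes ring C, makes C3 quaternary and delivers a C1 ketone whose C13 hydrogens later build the butenolide. The precursor is the ring A-fused cyclobutane carrying an exo C3 methyl, a C9 triethylsilyl ether and an endo diazoacetonyl arm on C9.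

Key step: step 12

**Remarks on the chemistry**
- Face labels: exo is the convex face of the cis-bicyclo[3.2.0]heptane and of the later tricycle (the face of H4 and H8); endo is the concave face. Bicyclic names use bicyclo[3.2.0]heptane locants.
- Assumption: reagents reach the bicyclic and tricyclic intermediates from the convex face; this governs the methylation, the epoxidation and the C1 reduction.
- Assumption: the C9 oxygen is masked as a triethylsilyl ether (bulkier and more robust than a trimethylsilyl ether) and C7 as a tert-butyldimethylsilyl ether, so that C9 alone can be unmasked after the key step.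
- Assumption: where an alkene geometry or a stereocentre is erased by the following operation (olefination product, its epoxide, the ozonide, the aldol adduct), it is left undefined.
- Assumption: the five starting materials are taken as commercial.

**Route**

Step 1
Reactants: 1 (S)-4-(tert-butyldimethylsilyloxy)cyclopent-2-en-1-one
Product: 2 (1R,4S)-4-(tert-butyldimethylsilyloxy)-1-methylcyclopent-2-en-1-ol (hydroxyl cis to the silyloxy group)
Conditions: MeLi, Et2O, −78 °C; aq. NH4Cl
Reagents that add atoms: methyllithium, [Li]C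
Why: Carbonyl 1,2-addition of an organolithium at low temperature outruns conjugate addition and enolisation, and the reagent should approach C7 anti to the C5 silyloxy group so that the new hydroxyl is cis to it, the minor epimer being removed by chromatography.

Step 2
Reactants: 2 (1R,4S)-4-(tert-butyldimethylsilyloxy)-1-methylcyclopent-2-en-1-ol
Product: 3 (1R,4S)-1,4-bis(tert-butyldimethylsilyloxy)-1-methylcyclopent-2-ene
Conditions: TBSOTf, 2,6-lutidine, CH2Cl2, 0 °C
Reagents that add atoms: tert-butyldimethylsilyl trifluoromethanesulfonate, CC(C)(C)[Si](C)(C)OS(=O)(=O)C(F)(F)F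
Why: Silyl triflate silylation with a hindered pyridine base is the standard way to cap a tertiary alcohol, and the tert-butyldimethylsilyl ether is chosen to outlast the later removal of the C9 triethylsilyl group.

Step 3
Reactants: 3 (1R,4S)-1,4-bis(tert-butyldimethylsilyloxy)-1-methylcyclopent-2-ene; 4 trichloroacetyl chloride
Product: 6 7,7-dichloro-2-exo,4-exo-bis(tert-butyldimethylsilyloxy)-4-endo-methyl-cis-bicyclo[3.2.0]heptan-6-one, via dichloroketene 5 (not isolated)
Conditions: Zn–Cu couple, Et2O/DME, 25 °C, slow addition of 4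
Reagents that add atoms: trichloroacetyl chloride (compound 4), ClC(=O)C(Cl)(Cl)Cl
Why: Thermal ketene–alkene [2+2] cycloaddition with dichloroketene, the ketene that reliably engages unactivated cyclopentenes, should take place on the ring face that carries only the C7 methyl (both silyloxy groups shield the other face) and should put the substituent-free carbonyl carbon on C8 next to quaternary C7 while the bulky CCl2 terminus bonds to the less crowded C4, which sets the cis ring fusion at C4 and C8.

Step 4
Reactants: 6 7,7-dichloro-2-exo,4-exo-bis(tert-butyldimethylsilyloxy)-4-endo-methyl-cis-bicyclo[3.2.0]heptan-6-one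
Product: 7 2-exo,4-exo-bis(tert-butyldimethylsilyloxy)-4-endo-methyl-cis-bicyclo[3.2.0]heptan-6-one
Conditions: Zn, NH4Cl, MeOH, 25 °C
Reagents that add atoms: none
Why: Zinc reductive dehalogenation of an alpha,alpha-dichlorocyclobutanone is routine and leaves the silyl ethers and the ring stereocentres untouched.

Step 5
Reactants: 7 2-exo,4-exo-bis(tert-butyldimethylsilyloxy)-4-endo-methyl-cis-bicyclo[3.2.0]heptan-6-one
Product: 8 2-exo,4-exo-bis(tert-butyldimethylsilyloxy)-4-endo,7-exo-dimethyl-cis-bicyclo[3.2.0]heptan-6-one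
Conditions: LiN(SiMe3)2, THF, −78 °C; MeI, −78 to −20 °C
Reagents that add atoms: iodomethane, CI
Why: Kinetic enolate alkylation in which the base removes a C3 methylene proton (an enolate toward the ring-fusion carbon C8 is too strained) and iodomethane enters from the convex face, giving the exo methyl group, which is also the thermodynamically preferred epimer and leaves C3–H on the concave face.

Step 6
Reactants: 8 2-exo,4-exo-bis(tert-butyldimethylsilyloxy)-4-endo,7-exo-dimethyl-cis-bicyclo[3.2.0]heptan-6-one; 9 trimethyl phosphonoacetate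
Product: 10 methyl 2-[2-exo,4-exo-bis(tert-butyldimethylsilyloxy)-4-endo,7-exo-dimethyl-cis-bicyclo[3.2.0]heptan-6-ylidene]acetate
Conditions: NaH, THF, 0 to 25 °C
Reagents that add atoms: trimethyl phosphonoacetate (compound 9), COC(=O)CP(=O)(OC)OC
Why: Horner–Wadsworth–Emmons olefination works well on strained, electrophilic cyclobutanones, either alkene geometry is acceptable because C13 becomes a methylene group two steps later, and any base-induced equilibration at C3 favours the exo methyl epimer already present.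

Step 7
Reactants: 10 methyl 2-[2-exo,4-exo-bis(tert-butyldimethylsilyloxy)-4-endo,7-exo-dimethyl-cis-bicyclo[3.2.0]heptan-6-ylidene]acetate
Product: 11 methyl 2-exo,4-exo-bis(tert-butyldimethylsilyloxy)-4-endo,7-exo-dimethylspiro[cis-bicyclo[3.2.0]heptane-6,2'-oxirane]-3'-carboxylate (oxirane oxygen exo)
Conditions: DMDO, acetone, 0 to 25 °C
Reagents that add atoms: dimethyldioxirane, CC1(C)OO1
Why: Dioxirane epoxidation is neutral, tolerates the silyl ethers and is effective on beta,beta-disubstituted enoates, and oxygen should be delivered to the convex face of the alkylidenecyclobutane because the concave face is covered by ring A and its endo C7 methyl, which sets the C9–O bond exo.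

Step 8
Reactants: 11 methyl 2-exo,4-exo-bis(tert-butyldimethylsilyloxy)-4-endo,7-exo-dimethylspiro[cis-bicyclo[3.2.0]heptane-6,2'-oxirane]-3'-carboxylate
Product: 12 methyl 2-[6-exo-hydroxy-2-exo,4-exo-bis(tert-butyldimethylsilyloxy)-4-endo,7-exo-dimethyl-cis-bicyclo[3.2.0]heptan-6-yl]acetate (acetate arm endo)
Conditions: SmI2, HMPA, MeOH, THF, −78 °C
Reagents that add atoms: none
Why: Samarium diiodide reduction of an alpha,beta-epoxy ester cleaves the C13–O bond next to the carbonyl and leaves the C9–O bond in place, so the beta-hydroxy ester keeps the C9 configuration set in the epoxidation, with oxygen exo and the acetate arm endo.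

Step 9
Reactants: 12 methyl 2-[6-exo-hydroxy-2-exo,4-exo-bis(tert-butyldimethylsilyloxy)-4-endo,7-exo-dimethyl-cis-bicyclo[3.2.0]heptan-6-yl]acetate
Product: 13 methyl 2-[6-exo-triethylsilyloxy-2-exo,4-exo-bis(tert-butyldimethylsilyloxy)-4-endo,7-exo-dimethyl-cis-bicyclo[3.2.0]heptan-6-yl]acetate
Conditions: TESOTf, 2,6-lutidine, CH2Cl2, −78 to 0 °C
Reagents that add atoms: triethylsilyl trifluoromethanesulfonate, CC[Si](CC)(CC)OS(=O)(=O)C(F)(F)F
Why: Silyl triflate silylation of the tertiary cyclobutanol installs a group that excludes O–H insertion in the carbenoid step, is hindered enough to disfavour attack of the carbenoid on oxygen, and can later be removed in the presence of the two tert-butyldimethylsilyl ethers.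

Step 10
Reactants: 13 methyl 2-[6-exo-triethylsilyloxy-2-exo,4-exo-bis(tert-butyldimethylsilyloxy)-4-endo,7-exo-dimethyl-cis-bicyclo[3.2.0]heptan-6-yl]acetate
Product: 14 2-[6-exo-triethylsilyloxy-2-exo,4-exo-bis(tert-butyldimethylsilyloxy)-4-endo,7-exo-dimethyl-cis-bicyclo[3.2.0]heptan-6-yl]acetic acid
Conditions: LiOH, THF/MeOH/H2O, 25 °C; dilute HCl to pH 4
Reagents that add atoms: lithium hydroxide, [Li+].[OH-]
Why: Ester saponification with lithium hydroxide is compatible with the tertiary and secondary silyl ethers and gives the acid needed for one-carbon extension.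

Step 11
Reactants: 14 2-[6-exo-triethylsilyloxy-2-exo,4-exo-bis(tert-butyldimethylsilyloxy)-4-endo,7-exo-dimethyl-cis-bicyclo[3.2.0]heptan-6-yl]acetic acid
Product: 16 1-diazo-3-[6-exo-triethylsilyloxy-2-exo,4-exo-bis(tert-butyldimethylsilyloxy)-4-endo,7-exo-dimethyl-cis-bicyclo[3.2.0]heptan-6-yl]propan-2-one, via mixed anhydride 15 (not isolated)
Conditions: i-BuOCOCl, N-methylmorpholine, THF, −20 °C; then CH2N2, Et2O, −20 to 0 °C
Reagents that add atoms: isobutyl chloroformate, CC(C)COC(Cl)=O (its atoms are kept only in 15); diazomethane, C=[N+]=[N-]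
Why: Acylation of diazomethane by a mixed carbonic anhydride (the first stage of the Arndt–Eistert sequence) gives the diazomethyl ketone without the hydrogen chloride that an acid chloride route would release onto the silyl ethers.

Step 12
Reactants: 16 1-diazo-3-[6-exo-triethylsilyloxy-2-exo,4-exo-bis(tert-butyldimethylsilyloxy)-4-endo,7-exo-dimethyl-cis-bicyclo[3.2.0]heptan-6-yl]propan-2-one
Product: 17 3,5-bis(tert-butyldimethylsilyloxy)-3,7-dimethyl-1-triethylsilyloxy-cis-syn-cis-tricyclo[5.3.0.0(2,6)]decan-9-one (C1 ketone; quaternary C3; silyl ethers at C5, C7 and C9 in target numbering)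
Conditions: Rh2(OAc)4 (1 mol %), CH2Cl2, 25 °C, slow addition of 16
Reagents that add atoms: none
Why: Dirhodium tetraacetate expels dinitrogen from 16 to give an electrophilic rhodium carbenoid at C2, which inserts into the C3–H bond through a concerted three-centre, hydride-transfer-like transition state; the closest known reaction type is the rhodium-catalysed intramolecular 1,5 C–H insertion of diazomethyl ketones into tertiary C–H bonds that gives cyclopentanones. Ring C closes by formation of the C2–C3 bond in a five-membered, cis-fused mode on the concave face, the only geometry the C9–C13–C1 tether allows. The one new stereocentre, quaternary C3, is formed with retention, so it is controlled by the exo methyl group placed in step 5 and by the endo position of the arm set in steps 7 and 8. The step needs site selectivity for C3–H over C8–H and chemoselectivity for carbon over oxygen: C8–H lies on the opposite cyclobutane face and would demand a trans-fused ring, C3–H is tertiary and five atoms from the carbenoid, and the C9 oxygen carries a bulky triethylsilyl group while no free hydroxyl is present. Slow addition at high dilution suppresses carbene dimerisation.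

Step 13
Reactants: 17 3,5-bis(tert-butyldimethylsilyloxy)-3,7-dimethyl-1-triethylsilyloxy-cis-syn-cis-tricyclo[5.3.0.0(2,6)]decan-9-one
Product: 18 3,5-bis(tert-butyldimethylsilyloxy)-1-hydroxy-3,7-dimethyl-cis-syn-cis-tricyclo[5.3.0.0(2,6)]decan-9-one (free C9 hydroxyl)
Conditions: HF·pyridine, pyridine, THF, 0 °C
Reagents that add atoms: none
Why: Buffered hydrogen fluoride–pyridine cleaves a triethylsilyl ether far faster than tert-butyldimethylsilyl ethers, so only the C9 hydroxyl is released, and the non-basic medium avoids retro-aldol cleavage of the beta-hydroxy ketone.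

Step 14
Reactants: 19 methyl 2-(hydroxymethyl)acrylate
Product: 20 methyl 2-[(tert-butyldimethylsilyloxy)methyl]acrylate
Conditions: TBSCl, imidazole, CH2Cl2, 25 °C
Reagents that add atoms: tert-butyldimethylsilyl chloride, CC(C)(C)[Si](C)(C)Cl
Why: Standard silylation of a primary alcohol with a silyl chloride and imidazole.

Step 15
Reactants: 20 methyl 2-[(tert-butyldimethylsilyloxy)methyl]acrylate
Product: 21 2-[(tert-butyldimethylsilyloxy)methyl]acrylic acid
Conditions: LiOH, THF/H2O, 0 to 25 °C; dilute HCl to pH 4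
Reagents that add atoms: lithium hydroxide, [Li+].[OH-]
Why: Saponification of the methyl ester at low temperature leaves the primary silyl ether and the acrylate double bond intact.

Step 16
Reactants: 18 3,5-bis(tert-butyldimethylsilyloxy)-1-hydroxy-3,7-dimethyl-cis-syn-cis-tricyclo[5.3.0.0(2,6)]decan-9-one; 21 2-[(tert-butyldimethylsilyloxy)methyl]acrylic acid
Product: 23 C9 2-[(tert-butyldimethylsilyloxy)methyl]acrylate ester of 18, via acid chloride 22 (not isolated)
Conditions: 21, Me2C=C(Cl)NMe2, CH2Cl2, 0 °C; then 18, Et3N, DMAP (cat.), 0 to 25 °C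
Reagents that add atoms: 2-[(tert-butyldimethylsilyloxy)methyl]acrylic acid (compound 21), C=C(CO[Si](C)(C)C(C)(C)C)C(=O)O; 1-chloro-N,N,2-trimethylprop-1-en-1-amine, CC(C)=C(Cl)N(C)C (its chlorine is kept only in 22)
Why: Nucleophile-catalysed acylation by an acid chloride made under neutral conditions should succeed because the tertiary C9 cyclobutanol lies on the open convex face, and the acrylate serves as a masked alpha-keto ester that could not be carried through an esterification as such.

Step 17
Reactants: 23 C9 2-[(tert-butyldimethylsilyloxy)methyl]acrylate ester of 18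
Product: 25 C9 3-(tert-butyldimethylsilyloxy)-2-oxopropanoate ester of 18, via ozonide 24 (not isolated)
Conditions: O3, CH2Cl2, −78 °C; then Me2S, −78 to 25 °C
Reagents that add atoms: ozone, [O-][O+]=O
Why: Ozonolysis with reductive work-up cleaves the only C=C bond, the 1,1-disubstituted acrylate, to the alpha-keto ester while the ketone and the silyl ethers are inert.

Step 18
Reactants: 25 C9 3-(tert-butyldimethylsilyloxy)-2-oxopropanoate ester of 18
Product: 27 tetracyclic butenolide ketone (target skeleton with C1 ketone and tert-butyldimethylsilyl ethers at C5-O, C7-O and the C12 CH2O group), via aldol adduct 26 (not isolated)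
Conditions: DBU (0.2 equiv), CH2Cl2, 0 to 25 °C
Reagents that add atoms: none
Why: Intramolecular aldol condensation in which the C13 enolate of the C1 ketone adds to the highly electrophilic C12 keto group in a five-membered ring closure (attack from C2 would need a seven-membered ring) and E1cB loss of water gives the butenolide conjugated to both carbonyl groups.

Step 19
Reactants: 27 tetracyclic butenolide ketone
Product: 28 C1 endo allylic alcohol (C1 epimer of the target configuration)
Conditions: NaBH4, CeCl3·7H2O, MeOH, −78 °C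
Reagents that add atoms: none
Why: Luche reduction gives 1,2-reduction of the enone carbonyl without touching the lactone or the conjugated double bond, and hydride should enter from the convex face because the concave face of ring C is screened by ring A and the endo C7 methyl, which places the hydroxyl on the concave face.

Step 20
Reactants: 28 C1 endo allylic alcohol; 29 tiglic acid ((E)-2-methylbut-2-enoic acid)
Product: 30 C1 exo tiglate (tris-silyl ether of the target core)
Conditions: PPh3, DIAD, THF, 0 to 25 °C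
Reagents that add atoms: tiglic acid (compound 29), C/C=C(\C)C(=O)O
Why: Mitsunobu esterification converts the allylic alcohol into its tiglate with inversion at C1, the carboxylate attacking from the open convex face, which sets the C1 configuration of the target and keeps the E geometry of the acid.

Step 21
Reactants: 30 C1 exo tiglate (tris-silyl ether)
Product: 31 triol (C5-OH, C7-OH and C12 CH2OH free; C1 tiglate)
Conditions: HF (48% aq.), MeCN, 0 to 25 °C
Reagents that add atoms: none
Why: Fluoride-driven cleavage of all three silyl ethers under acidic conditions avoids the basic media that could cause acyl migration or lactone opening.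

Step 22
Reactants: 31 triol
Product: 32 CNP0210373.1
Conditions: Ac2O, pyridine, 25 °C
Reagents that add atoms: acetic anhydride, CC(=O)OC(C)=O
Why: Acetylation with acetic anhydride in pyridine without a nucleophilic catalyst esterifies the primary and the secondary hydroxyl groups while the hindered tertiary C7 hydroxyl stays free, which gives the target.

**Compound list**

1 | (S)-4-(tert-butyldimethylsilyloxy)cyclopent-2-en-1-one | O=C1C=C[C@@H](O[Si](C)(C)C(C)(C)C)C1 | starting material
2 | (1R,4S)-4-(tert-butyldimethylsilyloxy)-1-methylcyclopent-2-en-1-ol | C1=C[C@@H](O[Si](C)(C)C(C)(C)C)C[C@@]1(C)O | intermediate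
3 | (1R,4S)-1,4-bis(tert-butyldimethylsilyloxy)-1-methylcyclopent-2-ene | C1=C[C@@H](O[Si](C)(C)C(C)(C)C)C[C@@]1(C)O[Si](C)(C)C(C)(C)C | intermediate
4 | trichloroacetyl chloride | ClC(=O)C(Cl)(Cl)Cl | starting material
5 | dichloroketene | ClC(Cl)=C=O | intermediate
6 | 7,7-dichloro-2-exo,4-exo-bis(tert-butyldimethylsilyloxy)-4-endo-methyl-cis-bicyclo[3.2.0]heptan-6-one | O=C1C(Cl)(Cl)[C@@H]2[C@@H](O[Si](C)(C)C(C)(C)C)C[C@@](C)(O[Si](C)(C)C(C)(C)C)[C@H]12 | intermediate
7 | 2-exo,4-exo-bis(tert-butyldimethylsilyloxy)-4-endo-methyl-cis-bicyclo[3.2.0]heptan-6-one | O=C1C[C@@H]2[C@@H](O[Si](C)(C)C(C)(C)C)C[C@@](C)(O[Si](C)(C)C(C)(C)C)[C@H]12 | intermediate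
8 | 2-exo,4-exo-bis(tert-butyldimethylsilyloxy)-4-endo,7-exo-dimethyl-cis-bicyclo[3.2.0]heptan-6-one | O=C1[C@@H](C)[C@@H]2[C@@H](O[Si](C)(C)C(C)(C)C)C[C@@](C)(O[Si](C)(C)C(C)(C)C)[C@H]12 | intermediate
9 | trimethyl phosphonoacetate | COC(=O)CP(=O)(OC)OC | starting material
10 | methyl 2-[2-exo,4-exo-bis(tert-butyldimethylsilyloxy)-4-endo,7-exo-dimethyl-cis-bicyclo[3.2.0]heptan-6-ylidene]acetate (alkene geometry open) | COC(=O)C=C1[C@@H](C)[C@@H]2[C@@H](O[Si](C)(C)C(C)(C)C)C[C@@](C)(O[Si](C)(C)C(C)(C)C)[C@H]12 | intermediate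
11 | methyl 2-exo,4-exo-bis(tert-butyldimethylsilyloxy)-4-endo,7-exo-dimethylspiro[cis-bicyclo[3.2.0]heptane-6,2'-oxirane]-3'-carboxylate, oxirane oxygen exo (C13 open) | COC(=O)C1O[C@]12[C@@H](C)[C@@H]3[C@@H](O[Si](C)(C)C(C)(C)C)C[C@@](C)(O[Si](C)(C)C(C)(C)C)[C@H]23 | intermediate
12 | methyl 2-[6-exo-hydroxy-2-exo,4-exo-bis(tert-butyldimethylsilyloxy)-4-endo,7-exo-dimethyl-cis-bicyclo[3.2.0]heptan-6-yl]acetate | COC(=O)C[C@]1(O)[C@@H](C)[C@@H]2[C@@H](O[Si](C)(C)C(C)(C)C)C[C@@](C)(O[Si](C)(C)C(C)(C)C)[C@H]12 | intermediate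
13 | methyl 2-[6-exo-triethylsilyloxy-2-exo,4-exo-bis(tert-butyldimethylsilyloxy)-4-endo,7-exo-dimethyl-cis-bicyclo[3.2.0]heptan-6-yl]acetate | COC(=O)C[C@]1(O[Si](CC)(CC)CC)[C@@H](C)[C@@H]2[C@@H](O[Si](C)(C)C(C)(C)C)C[C@@](C)(O[Si](C)(C)C(C)(C)C)[C@H]12 | intermediate
14 | 2-[6-exo-triethylsilyloxy-2-exo,4-exo-bis(tert-butyldimethylsilyloxy)-4-endo,7-exo-dimethyl-cis-bicyclo[3.2.0]heptan-6-yl]acetic acid | OC(=O)C[C@]1(O[Si](CC)(CC)CC)[C@@H](C)[C@@H]2[C@@H](O[Si](C)(C)C(C)(C)C)C[C@@](C)(O[Si](C)(C)C(C)(C)C)[C@H]12 | intermediate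
15 | mixed isobutyl carbonic anhydride of 14 | CC(C)COC(=O)OC(=O)C[C@]1(O[Si](CC)(CC)CC)[C@@H](C)[C@@H]2[C@@H](O[Si](C)(C)C(C)(C)C)C[C@@](C)(O[Si](C)(C)C(C)(C)C)[C@H]12 | intermediate
16 | 1-diazo-3-[6-exo-triethylsilyloxy-2-exo,4-exo-bis(tert-butyldimethylsilyloxy)-4-endo,7-exo-dimethyl-cis-bicyclo[3.2.0]heptan-6-yl]propan-2-one | [N-]=[N+]=CC(=O)C[C@]1(O[Si](CC)(CC)CC)[C@@H](C)[C@@H]2[C@@H](O[Si](C)(C)C(C)(C)C)C[C@@](C)(O[Si](C)(C)C(C)(C)C)[C@H]12 | intermediate
17 | 3,5-bis(tert-butyldimethylsilyloxy)-3,7-dimethyl-1-triethylsilyloxy-cis-syn-cis-tricyclo[5.3.0.0(2,6)]decan-9-one | O=C1C[C@]2(C)[C@@H]3[C@@H](O[Si](C)(C)C(C)(C)C)C[C@@](C)(O[Si](C)(C)C(C)(C)C)[C@@H]3[C@@]2(C1)O[Si](CC)(CC)CC | intermediate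
18 | 3,5-bis(tert-butyldimethylsilyloxy)-1-hydroxy-3,7-dimethyl-cis-syn-cis-tricyclo[5.3.0.0(2,6)]decan-9-one | O=C1C[C@]2(C)[C@@H]3[C@@H](O[Si](C)(C)C(C)(C)C)C[C@@](C)(O[Si](C)(C)C(C)(C)C)[C@@H]3[C@@]2(C1)O | intermediate
19 | methyl 2-(hydroxymethyl)acrylate | C=C(CO)C(=O)OC | starting material
20 | methyl 2-[(tert-butyldimethylsilyloxy)methyl]acrylate | C=C(CO[Si](C)(C)C(C)(C)C)C(=O)OC | intermediate
21 | 2-[(tert-butyldimethylsilyloxy)methyl]acrylic acid | C=C(CO[Si](C)(C)C(C)(C)C)C(=O)O | intermediate
22 | 2-[(tert-butyldimethylsilyloxy)methyl]acryloyl chloride | C=C(CO[Si](C)(C)C(C)(C)C)C(Cl)=O | intermediate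
23 | C9 2-[(tert-butyldimethylsilyloxy)methyl]acrylate ester of 18 | O=C1C[C@]2(C)[C@@H]3[C@@H](O[Si](C)(C)C(C)(C)C)C[C@@](C)(O[Si](C)(C)C(C)(C)C)[C@@H]3[C@@]2(C1)OC(=O)C(=C)CO[Si](C)(C)C(C)(C)C | intermediate
24 | 1,2,4-trioxolane (ozonide) of 23 (ring carbon open) | O=C1C[C@]2(C)[C@@H]3[C@@H](O[Si](C)(C)C(C)(C)C)C[C@@](C)(O[Si](C)(C)C(C)(C)C)[C@@H]3[C@@]2(C1)OC(=O)C4(CO[Si](C)(C)C(C)(C)C)OCOO4 | intermediate
25 | C9 3-(tert-butyldimethylsilyloxy)-2-oxopropanoate ester of 18 | O=C1C[C@]2(C)[C@@H]3[C@@H](O[Si](C)(C)C(C)(C)C)C[C@@](C)(O[Si](C)(C)C(C)(C)C)[C@@H]3[C@@]2(C1)OC(=O)C(=O)CO[Si](C)(C)C(C)(C)C | intermediate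
26 | aldol adduct: saturated gamma-lactone with C12 hydroxyl and C13–H (C12 and C13 open) | O=C1C[C@]2(C)[C@@H]3[C@@H](O[Si](C)(C)C(C)(C)C)C[C@@](C)(O[Si](C)(C)C(C)(C)C)[C@@H]3[C@@]23OC(=O)C(O)(CO[Si](C)(C)C(C)(C)C)C13 | intermediate
27 | tetracyclic butenolide ketone (C1 ketone; silyl ethers at C5-O, C7-O and C12 CH2O) | O=C1C[C@]2(C)[C@@H]3[C@@H](O[Si](C)(C)C(C)(C)C)C[C@@](C)(O[Si](C)(C)C(C)(C)C)[C@@H]3[C@@]23OC(=O)C(CO[Si](C)(C)C(C)(C)C)=C13 | intermediate
28 | C1 endo allylic alcohol | O[C@@H]1C[C@]2(C)[C@@H]3[C@@H](O[Si](C)(C)C(C)(C)C)C[C@@](C)(O[Si](C)(C)C(C)(C)C)[C@@H]3[C@@]23OC(=O)C(CO[Si](C)(C)C(C)(C)C)=C13 | intermediate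
29 | tiglic acid, (E)-2-methylbut-2-enoic acid | C/C=C(\C)C(=O)O | starting material
30 | C1 exo tiglate, tris-silyl ether | C/C=C(\C)C(=O)O[C@H]1C[C@]2(C)[C@@H]3[C@@H](O[Si](C)(C)C(C)(C)C)C[C@@](C)(O[Si](C)(C)C(C)(C)C)[C@@H]3[C@@]23OC(=O)C(CO[Si](C)(C)C(C)(C)C)=C13 | intermediate
31 | triol with C1 tiglate | C/C=C(\C)C(=O)O[C@H]1C[C@]2(C)[C@@H]3[C@@H](O)C[C@@](C)(O)[C@@H]3[C@@]23OC(=O)C(CO)=C13 | intermediate
32 | CNP0210373.1 (C1 tiglate, C5 acetate, C7 tertiary alcohol, C12 acetoxymethyl butenolide) | C/C=C(\C)C(=O)O[C@H]1C[C@]2(C)[C@@H]3[C@@H](OC(C)=O)C[C@@](C)(O)[C@@H]3[C@@]23OC(=O)C(COC(C)=O)=C13 | target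

**Step count**

Total step count: 22 (20 in the main line, 2 for acid 21).
Longest linear sequence: 20 steps (steps 1 to 13 and 16 to 22).

**Steps most likely to fail**

Step 12. The carbenoid may be intercepted by the C9 silyl ether oxygen (ylide formation followed by silyl shift), or the insertion at the crowded cyclobutane methine may be too slow and carbene dimerisation may take over. The fallback sets out from 7 and comes back at 18; it builds ring C by enolate alkylation and carbonyl allylation instead of C–H insertion. Alkylation of the lithium enolate of 7 (LiN(SiMe3)2, THF, −78 °C) with 2-(iodomethyl)-3-(trimethylsilyl)prop-1-ene on the convex face should give the allylsilane ketone F1. A second enolisation and methylation with MeI, again from the convex face, pushes the arm to the concave face and gives the quaternary ketone F2. EtAlCl2 (CH2Cl2, −78 °C) would then trigger intramolecular Hosomi–Sakurai addition of the allylsilane to the C9 ketone, which can only give cis-fused ring C with the C9 hydroxyl exo, the methylenecyclopentanol F3. Ozonolysis (O3, CH2Cl2, −78 °C, through the ozonide F4, then Me2S) turns the exocyclic methylene into the C1 ketone and delivers 18, from which steps 16 to 22 follow unchanged.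

Step 3. Regiocontrol may be insufficient (the ketene carbonyl carbon bonding to C4 instead of C8), or facial control incomplete, because both alkene carbons are secondary and flanked by oxygenated carbons. The fallback sets out from 1 and comes back at 8; it uses a polar ynamine–enone [2+2] cycloaddition (Ficini reaction), in which the enone polarity fixes the regiochemistry. 1 and N,N-diethylprop-1-yn-1-amine (MeCN, 25 °C) should give the aminocyclobutene ketone F5: the methyl-bearing ynamine carbon attacks C4 anti to the silyloxy group and the enolate carbon C8 closes onto the keteniminium carbon. Wittig methylenation of the C7 ketone (Ph3P=CH2, THF, −78 to 0 °C) gives the methylene enamine F6. Mild aqueous acid (AcOH/NaOAc, THF/H2O) hydrolyses the enamine, and DBU equilibrates C3 to the exo methyl epimer, giving the methylene cyclobutanone F7. Hydrogen-atom-transfer hydration (Mukaiyama conditions: Co(acac)2 cat., PhSiH3, O2, i-PrOH, 25 °C) should trap the tertiary C7 radical on the convex face and give the tertiary alcohol F8 with the hydroxyl exo and the methyl endo. TBSOTf/2,6-lutidine then gives 8.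

Step 16. Acylation of the tertiary cyclobutanol may be slow, so that elimination across C9–C13 or retro-aldol cleavage of the beta-hydroxy ketone competes. The fallback sets out from 18 and comes back at 27; it acylates with a much smaller, more reactive electrophile and builds C12 afterwards. Methyl chlorooxoacetate (pyridine, DMAP cat., CH2Cl2, 0 °C) gives the mixed oxalate F9. LiN(SiMe3)2 (THF, −78 °C) effects Dieckmann-type closure of the C13 enolate onto the distal ester carbonyl with loss of methoxide, giving the enolised alpha-keto lactone F10. Tf2O/2,6-lutidine (CH2Cl2, −78 °C) gives the enol triflate F11. Stille coupling with Bu3SnCH2OH (Pd(PPh3)4, LiCl, dioxane, 80 °C) gives the hydroxymethyl butenolide F12, and TBSCl/imidazole returns 27.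

Further compounds
F1 | step 12 | 2-exo,4-exo-bis(tert-butyldimethylsilyloxy)-4-endo-methyl-7-exo-[2-(trimethylsilylmethyl)allyl]-cis-bicyclo[3.2.0]heptan-6-one | O=C1[C@@H](CC(=C)C[Si](C)(C)C)[C@@H]2[C@@H](O[Si](C)(C)C(C)(C)C)C[C@@](C)(O[Si](C)(C)C(C)(C)C)[C@H]12
F2 | step 12 | 2-exo,4-exo-bis(tert-butyldimethylsilyloxy)-4-endo,7-exo-dimethyl-7-endo-[2-(trimethylsilylmethyl)allyl]-cis-bicyclo[3.2.0]heptan-6-one | O=C1[C@](C)(CC(=C)C[Si](C)(C)C)[C@@H]2[C@@H](O[Si](C)(C)C(C)(C)C)C[C@@](C)(O[Si](C)(C)C(C)(C)C)[C@H]12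
F3 | step 12 | 3,5-bis(tert-butyldimethylsilyloxy)-3,7-dimethyl-9-methylene-cis-syn-cis-tricyclo[5.3.0.0(2,6)]decan-1-ol | C=C1C[C@]2(C)[C@@H]3[C@@H](O[Si](C)(C)C(C)(C)C)C[C@@](C)(O[Si](C)(C)C(C)(C)C)[C@@H]3[C@@]2(C1)O
F4 | step 12 | spiro 1,2,4-trioxolane (ozonide) of F3 at C1 | C14(OCOO4)C[C@]2(C)[C@@H]3[C@@H](O[Si](C)(C)C(C)(C)C)C[C@@](C)(O[Si](C)(C)C(C)(C)C)[C@@H]3[C@@]2(C1)O
F5 | step 3 | 7-(diethylamino)-6-methyl-4-exo-(tert-butyldimethylsilyloxy)-cis-bicyclo[3.2.0]hept-6-en-2-one | CCN(CC)C1=C(C)[C@@H]2[C@@H](O[Si](C)(C)C(C)(C)C)CC(=O)[C@H]12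
F6 | step 3 | N,N-diethyl-6-methyl-2-methylene-4-exo-(tert-butyldimethylsilyloxy)-cis-bicyclo[3.2.0]hept-6-en-7-amine | CCN(CC)C1=C(C)[C@@H]2[C@@H](O[Si](C)(C)C(C)(C)C)CC(=C)[C@H]12
F7 | step 3 | 2-exo-(tert-butyldimethylsilyloxy)-7-exo-methyl-4-methylene-cis-bicyclo[3.2.0]heptan-6-one | O=C1[C@@H](C)[C@@H]2[C@@H](O[Si](C)(C)C(C)(C)C)CC(=C)[C@H]12
F8 | step 3 | 2-exo-(tert-butyldimethylsilyloxy)-4-exo-hydroxy-4-endo,7-exo-dimethyl-cis-bicyclo[3.2.0]heptan-6-one | O=C1[C@@H](C)[C@@H]2[C@@H](O[Si](C)(C)C(C)(C)C)C[C@@](C)(O)[C@H]12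
F9 | step 16 | C9 methyl oxalate ester of 18 | O=C1C[C@]2(C)[C@@H]3[C@@H](O[Si](C)(C)C(C)(C)C)C[C@@](C)(O[Si](C)(C)C(C)(C)C)[C@@H]3[C@@]2(C1)OC(=O)C(=O)OC
F10 | step 16 | C12 hydroxy butenolide ketone (enol of the alpha-keto lactone) | O=C1C[C@]2(C)[C@@H]3[C@@H](O[Si](C)(C)C(C)(C)C)C[C@@](C)(O[Si](C)(C)C(C)(C)C)[C@@H]3[C@@]23OC(=O)C(O)=C13
F11 | step 16 | C12 enol triflate of the butenolide ketone | O=C1C[C@]2(C)[C@@H]3[C@@H](O[Si](C)(C)C(C)(C)C)C[C@@](C)(O[Si](C)(C)C(C)(C)C)[C@@H]3[C@@]23OC(=O)C(OS(=O)(=O)C(F)(F)F)=C13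
F12 | step 16 | C12 hydroxymethyl butenolide ketone | O=C1C[C@]2(C)[C@@H]3[C@@H](O[Si](C)(C)C(C)(C)C)C[C@@](C)(O[Si](C)(C)C(C)(C)C)[C@@H]3[C@@]23OC(=O)C(CO)=C13
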